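The numbers come from no measurement; no experiment stands behind them.

The pitfall in this flask is to count the whole carrier as working: 7.50 mM of carrier at 0.70 M⁻¹ min⁻¹ over 8.0 h gives 92.0% on paper, but starting material meets fresh carrier, and fresh carrier is one form among three.

starting material 0.050 M; salt in the second phase 1.10 equiv; spent carrier 15 mol%; time 8.0 h; volume of the second phase over the first 0.25

    spent carrier + salt in the second phase ⇌ fresh carrier + spent salt in the second phase (K1 = 2.0, k1 = 0.15 M⁻¹ min⁻¹)
    starting material + fresh carrier → product + spent carrier (k2 = 0.70 M⁻¹ min⁻¹)
    2 fresh carrier ⇌ resting dimer, settled at all times (K3 = 210 M⁻¹)
    crystals ⇌ product, rate k4*(cs4 - [product]) while solid is left; crystals form when [product] > cs4 (cs4 = 24 mM, k4 = 0.17 min⁻¹)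

- amounts and yields of product count crystals too
- where a step has two of a species, its rate is k times that concentration squared, and two are used at each turn
- in the second phase: salt in the second phase, spent salt in the second phase; everything else is in the first
- charges count per volume of the first phase; a concentration in a rate is the amount of a species over the volume of its own phase; every rate counts per litre of the first phase
- given per volume of solution although it is solid: crystals
- run time (flask): 8.0 h

* product and crystals together at 8.0 h, in percent of the starting material charged
* concentration of product in solution at 8.0 h, in percent of saturation

If fresh carrier holds steady, starting material decays pseudo-first-order, with a time constant of one over k2 times fresh carrier. I therefore need one number, the run time over that constant, and must replace the curve of fresh carrier by its mean.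

Salt remakes fresh carrier and starting material uses it, so fresh over spent carrier is the ratio of two frequencies. I take a mid-run state: a quarter of the starting material gone, and salt spent by that plus half the carrier, 16.2 mM. With salt counted in its own phase, spent carrier turns at 0.0233 min⁻¹, and fresh carrier at 0.0311 min⁻¹, the back step included.

The carrier balance counts fresh, spent, and two per resting dimer, the dimer being 210 M⁻¹ times fresh carrier squared. It gives fresh carrier 2.28 mM.

The reach, fresh carrier times k2 times the run time, is 0.765, and one minus its negative exponential gives a yield of 53.5%.

Was one number enough? The same balance gives 2.43 mM at the start's ratio and 2.11 mM with half gone. Reckoned as if held for the whole run, those two give yields of 50.8% and 55.8%.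

My 26.7 mM of product passes the solubility of 24 mM, so crystals form. Solution then stands above saturation by rate over k4, at 101%.

The forecast gives 51.5% and 100.9%, and says: “Much carrier rests as dimer”.

The flask gives 51.7% and 101%. Fresh carrier stood at 28.9%, 30.0% and 28.2% of the catalyst charged after 0.800 h, 4.00 h and 8.00 h, against my mean of 30.4%. For the neighbour flask charged with 0.020 M, at the same fractions gone every term of my ratio scales with the charge, so I keep the ratio, but its 3.00 mM of carrier yields fresh carrier 1.08 mM. The reach falls to 0.361, a yield of 30.3%. That neighbour flask gives 28.8%.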